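**Strategy.** Ring B (C5–C10) is a p‑menthane in disguise: the C8 methyl sits para to C5, which carries the gem‑dimethyl carbon C4. (R)‑Carvone therefore supplies ring B, the C5 stereocentre, the C8 methyl and the C9 carbonyl, and its isopropenyl carbon becomes C4. Two enolate alkylations set quaternary C10. The key step, an iron‑hydride‑initiated radical cyclisation, joins the olefinic carbons C4 (isopropenyl) and C3 (vinyl sulfone), creating the gem‑dimethyl quaternary carbon and closing trans‑fused ring A (C1–C5, C10) on the existing ring B in one operation. Its precursor is a monocyclic 6,6‑disubstituted carvone. The sulfone is then erased and the C9 enol triflate receives the side chain.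

Key step: step 5

Remark on numbering (drimane convention): ring A = C1–C5 with C10; ring B = C5–C10; methyl groups on C4 (two), C8 and C10; side chain C11–C17 on C9, the ester carbon being attached to C17.

Step 1
Reactants: 1 phenyl vinyl sulfone
Product: 2 2-(phenylsulfonyl)prop-2-en-1-ol
Conditions: aq. CH2O (37 %), DABCO (20 mol %), THF, 23 °C
Reagents that add atoms: formaldehyde (C=O)
Why: The Morita–Baylis–Hillman reaction of the vinyl sulfone with formaldehyde should place the hydroxymethyl group on the α‑carbon; no stereocentre is formed.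

Step 2
Reactants: 2 2-(phenylsulfonyl)prop-2-en-1-ol
Product: 3 3-bromo-2-(phenylsulfonyl)prop-1-ene
Conditions: PBr3, Et2O, 0 °C
Reagents that add atoms: phosphorus tribromide (BrP(Br)Br)
Why: Bromination of a primary allylic alcohol with PBr3 (substitution of the phosphite ester by bromide) should give the allylic bromide; the 2‑sulfonylallyl unit is symmetric, so direct and allylic substitution lead to the same product.

Step 3
Reactants: 4 (R)-carvone
Product: 6 (5R)-2,6-dimethyl-5-(prop-1-en-2-yl)cyclohex-2-en-1-one (6-methylcarvone as a mixture of C6 epimers), via carvone lithium dienolate 5 (not isolated)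
Conditions: LiN(i-Pr)2, THF, −78 °C; MeI, −78 → 0 °C
Reagents that add atoms: iodomethane (CI)
Why: Kinetic α′‑deprotonation and C‑methylation of the cross‑conjugated dienolate (enolate alkylation) should install the future C10 methyl; the new centre is re‑enolised in step 4, so its configuration does not matter.

Step 4
Reactants: 6 6-methylcarvone; 3 3-bromo-2-(phenylsulfonyl)prop-1-ene
Product: 8 (5S,6S)-2,6-dimethyl-6-[2-(phenylsulfonyl)prop-2-en-1-yl]-5-(prop-1-en-2-yl)cyclohex-2-en-1-one, via methylcarvone lithium dienolate 7 (not isolated)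
Conditions: LiN(i-Pr)2, THF, −78 °C; then 3, −78 → −20 °C
Reagents that add atoms: none
Why: Enolate alkylation with the activated allylic bromide should create the quaternary centre (future C10), the electrophile entering anti to the adjacent isopropenyl group (1,2‑induction), so that the methyl is cis and the sulfonylallyl arm trans to the isopropenyl group.

Step 5
Reactants: 8 (5S,6S)-2,6-dimethyl-6-[2-(phenylsulfonyl)prop-2-en-1-yl]-5-(prop-1-en-2-yl)cyclohex-2-en-1-one
Product: 9 (4aS,8aS)-2,5,5,8a-tetramethyl-7-(phenylsulfonyl)-4a,5,6,7,8,8a-hexahydronaphthalen-1(4H)-one (mixture of epimers at the sulfonyl-bearing carbon)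
Conditions: Fe(acac)3 (30 mol %), PhSiH3, EtOH/ethylene glycol, 60 °C
Reagents that add atoms: none
Why: Hydrogen‑atom transfer from an iron hydride (formed from Fe(acac)3 and PhSiH3) to the CH2 terminus of the isopropenyl group should give the tertiary radical at C4, which adds to the unsubstituted terminus C3 of the vinyl sulfone; the resulting α‑sulfonyl radical is reduced by divalent iron and protonated by ethanol. The closest known reaction type is the iron‑catalysed reductive olefin coupling (metal‑hydride hydrogen‑atom transfer followed by a Giese addition), used here intramolecularly. Ring A closes in the 6‑endo‑trig mode, favoured over 5‑exo because C3 is the polarity‑matched, unhindered β‑carbon of the acceptor whereas C2 is fully substituted. The only new stereocentre, the sulfonyl‑bearing C2, forms as a mixture and is erased in step 6; the trans ring fusion follows from the existing C5 and C10 centres, whose two arms are trans‑diequatorial on ring B and can only bridge to a trans‑decalin. The step needs chemoselective hydrogen‑atom transfer to the electron‑rich 1,1‑disubstituted alkene in the presence of the enone and the vinyl sulfone, which the preference of such hydrides for electron‑rich, unhindered alkenes should secure. In polar terms C3 and C4 are both electrophilic sites, and the radical manifold reverses the polarity of C4 so that the two can be joined.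

Step 6
Reactants: 9 (4aS,8aS)-2,5,5,8a-tetramethyl-7-(phenylsulfonyl)-4a,5,6,7,8,8a-hexahydronaphthalen-1(4H)-one
Product: 11 (4aS,8aS)-2,5,5,8a-tetramethyl-3,4,4a,5,6,7,8,8a-octahydronaphthalen-1-yl trifluoromethanesulfonate, via bicyclic lithium enolate 10 (not isolated)
Conditions: Li, NH3(l)/THF, −78 °C; isoprene; evaporate NH3; PhNTf2, THF, 0 → 23 °C
Reagents that add atoms: N-phenylbis(trifluoromethanesulfonimide) (O=S(=O)(N(c1ccccc1)S(=O)(=O)C(F)(F)F)C(F)(F)F)
Why: Dissolving‑metal (Birch‑type) reduction should turn the enone into the only possible lithium enolate (C8=C9, C10 being quaternary) and cleave the secondary alkyl–sulfonyl bond in the same flask, and O‑triflation of that enolate should give the tetrasubstituted enol triflate; the sulfonyl‑bearing centre is erased and no stereocentre is formed.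

Step 7
Reactants: 11 enol triflate; 12 (4-iodobut-1-yn-1-yl)trimethylsilane
Product: 14 trimethyl{4-[(4aS,8aS)-2,5,5,8a-tetramethyl-3,4,4a,5,6,7,8,8a-octahydronaphthalen-1-yl]but-1-yn-1-yl}silane, via silylbutynylzinc iodide 13 (not isolated)
Conditions: 12, Zn dust, LiCl, THF, 40 °C; then 11, Pd(dppf)Cl2 (5 mol %), THF/NMP, 60 °C
Reagents that add atoms: none
Why: Zinc insertion into the primary iodide and Negishi sp3–sp2 cross‑coupling at the enol triflate, a coupling established for 2,6,6‑trimethylcyclohexenyl‑type triflates, should form C9–C11 and fix the tetrasubstituted C8=C9 alkene; the zinc reagent tolerates the silyl alkyne.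

Step 8
Reactants: 14 silyl alkyne
Product: 15 (4aS,8aS)-1-(but-3-yn-1-yl)-2,5,5,8a-tetramethyl-3,4,4a,5,6,7,8,8a-octahydronaphthalene
Conditions: K2CO3, MeOH, 23 °C
Reagents that add atoms: none
Why: Base‑catalysed methanolysis of the alkynyl–silicon bond (protodesilylation) should free the terminal alkyne without touching the tetrasubstituted alkene.

Step 9
Reactants: 15 terminal alkyne
Product: 17 (4aS,8aS)-1-[(3E)-4-iodo-3-methylbut-3-en-1-yl]-2,5,5,8a-tetramethyl-3,4,4a,5,6,7,8,8a-octahydronaphthalene, via alkenyldimethylalane 16 (not isolated)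
Conditions: Me3Al, Cp2ZrCl2 (25 mol %), CH2Cl2, 0 → 23 °C; then I2, THF, −30 °C
Reagents that add atoms: trimethylaluminium (C[Al](C)C); iodine (II)
Why: Zirconium‑catalysed carboalumination (Negishi carboalumination) adds methyl and aluminium syn across the terminal alkyne with methyl on the internal carbon, and iodinolysis with retention should give the (E)‑iodide, which sets the 13E geometry.

Step 10
Reactants: 18 methyl (2E)-4-bromobut-2-enoate
Product: 19 methyl (2R)-2-methylbut-3-enoate
Conditions: MeMgBr, CuBr·SMe2 (1 mol %), Taniaphos (1.2 mol %, the antipode that gives the (R)-ester), CH2Cl2, −78 °C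
Reagents that add atoms: methylmagnesium bromide (C[Mg]Br)
Why: Copper‑catalysed asymmetric allylic alkylation (SN2′) of the bromocrotonate should deliver the methyl group to the α‑carbon, the chiral ferrocenyl diphosphine on copper selecting the face and setting the (R) centre (C17).

Step 11
Reactants: 19 methyl (2R)-2-methylbut-3-enoate; 20 vinylboronic acid pinacol ester
Product: 21 methyl (2R,3E)-2-methyl-4-(4,4,5,5-tetramethyl-1,3,2-dioxaborolan-2-yl)but-3-enoate
Conditions: second-generation Grubbs catalyst (5 mol %), 1,4-benzoquinone (10 mol %), CH2Cl2, 40 °C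
Reagents that add atoms: none
Why: Olefin cross‑metathesis with the vinyl boronate should give the (E)‑alkenyl boronate under thermodynamic control (15E), benzoquinone suppressing alkene migration so that the α‑stereocentre is untouched.

Step 12
Reactants: 17 (E)-alkenyl iodide; 21 (E)-alkenyl boronate
Product: 22 methyl (2R,3E,5E)-2,6-dimethyl-8-[(4aS,8aS)-2,5,5,8a-tetramethyl-3,4,4a,5,6,7,8,8a-octahydronaphthalen-1-yl]octa-3,5-dienoate (CNP0152124.1)
Conditions: Pd(dppf)Cl2 (5 mol %), K3PO4 (aq.), THF, 23 °C
Reagents that add atoms: none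
Why: Suzuki–Miyaura coupling proceeds with retention at both alkenyl partners and should give the (13E,15E)‑diene, the mild phosphate base at room temperature being chosen to leave the α‑stereocentre of the β,γ‑unsaturated ester intact.

**Compound list**

1 | phenyl vinyl sulfone | C=CS(=O)(=O)c1ccccc1 | starting material
2 | 2-(phenylsulfonyl)prop-2-en-1-ol | OCC(=C)S(=O)(=O)c1ccccc1 | intermediate
3 | 3-bromo-2-(phenylsulfonyl)prop-1-ene | BrCC(=C)S(=O)(=O)c1ccccc1 | intermediate
4 | (R)-carvone, (5R)-2-methyl-5-(prop-1-en-2-yl)cyclohex-2-en-1-one | O=C1C(C)=CC[C@@H](C(C)=C)C1 | starting material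
5 | lithium cross-conjugated dienolate of 4 (O–Li on C1, C1=C6 and C2=C3, C5 unchanged) | [Li]OC1=C[C@H](C(C)=C)CC=C1C | intermediate
6 | (5R)-2,6-dimethyl-5-(prop-1-en-2-yl)cyclohex-2-en-1-one (6-methylcarvone, mixture of C6 epimers) | O=C1C(C)=CC[C@@H](C(C)=C)C1C | intermediate
7 | lithium cross-conjugated dienolate of 6 (O–Li on C1, C1=C6 and C2=C3, C5 unchanged) | [Li]OC1=C(C)[C@H](C(C)=C)CC=C1C | intermediate
8 | (5S,6S)-2,6-dimethyl-6-[2-(phenylsulfonyl)prop-2-en-1-yl]-5-(prop-1-en-2-yl)cyclohex-2-en-1-one | O=C1C(C)=CC[C@@H](C(C)=C)[C@]1(C)CC(=C)S(=O)(=O)c1ccccc1 | intermediate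
9 | (4aS,8aS)-2,5,5,8a-tetramethyl-7-(phenylsulfonyl)-4a,5,6,7,8,8a-hexahydronaphthalen-1(4H)-one (C7 epimers) | O=C1C(C)=CC[C@H]2C(C)(C)CC(S(=O)(=O)c3ccccc3)C[C@]12C | intermediate
10 | lithium (4aS,8aS)-2,5,5,8a-tetramethyl-3,4,4a,5,6,7,8,8a-octahydronaphthalen-1-olate | [Li]OC1=C(C)CC[C@H]2C(C)(C)CCC[C@]12C | intermediate
11 | (4aS,8aS)-2,5,5,8a-tetramethyl-3,4,4a,5,6,7,8,8a-octahydronaphthalen-1-yl trifluoromethanesulfonate | O=S(=O)(OC1=C(C)CC[C@H]2C(C)(C)CCC[C@]12C)C(F)(F)F | intermediate
12 | (4-iodobut-1-yn-1-yl)trimethylsilane | C[Si](C)(C)C#CCCI | starting material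
13 | [4-(trimethylsilyl)but-3-yn-1-yl]zinc iodide | C[Si](C)(C)C#CCC[Zn]I | intermediate
14 | trimethyl{4-[(4aS,8aS)-2,5,5,8a-tetramethyl-3,4,4a,5,6,7,8,8a-octahydronaphthalen-1-yl]but-1-yn-1-yl}silane | C[Si](C)(C)C#CCCC1=C(C)CC[C@H]2C(C)(C)CCC[C@]12C | intermediate
15 | (4aS,8aS)-1-(but-3-yn-1-yl)-2,5,5,8a-tetramethyl-3,4,4a,5,6,7,8,8a-octahydronaphthalene | C#CCCC1=C(C)CC[C@H]2C(C)(C)CCC[C@]12C | intermediate
16 | dimethyl{(1E)-2-methyl-4-[(4aS,8aS)-2,5,5,8a-tetramethyl-3,4,4a,5,6,7,8,8a-octahydronaphthalen-1-yl]but-1-en-1-yl}alane | C[Al](C)/C=C(\C)CCC1=C(C)CC[C@H]2C(C)(C)CCC[C@]12C | intermediate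
17 | (4aS,8aS)-1-[(3E)-4-iodo-3-methylbut-3-en-1-yl]-2,5,5,8a-tetramethyl-3,4,4a,5,6,7,8,8a-octahydronaphthalene | I/C=C(\C)CCC1=C(C)CC[C@H]2C(C)(C)CCC[C@]12C | intermediate
18 | methyl (2E)-4-bromobut-2-enoate | COC(=O)/C=C/CBr | starting material
19 | methyl (2R)-2-methylbut-3-enoate | COC(=O)[C@H](C)C=C | intermediate
20 | vinylboronic acid pinacol ester | C=CB1OC(C)(C)C(C)(C)O1 | starting material
21 | methyl (2R,3E)-2-methyl-4-(4,4,5,5-tetramethyl-1,3,2-dioxaborolan-2-yl)but-3-enoate | COC(=O)[C@H](C)/C=C/B1OC(C)(C)C(C)(C)O1 | intermediate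
22 | methyl (2R,3E,5E)-2,6-dimethyl-8-[(4aS,8aS)-2,5,5,8a-tetramethyl-3,4,4a,5,6,7,8,8a-octahydronaphthalen-1-yl]octa-3,5-dienoate | COC(=O)[C@H](C)/C=C/C=C(\C)CCC1=C(C)CC[C@H]2C(C)(C)CCC[C@]12C | target

**Step count.** Total: 12 steps. Longest linear sequence: 9 steps (1, 2, 4, 5, 6, 7, 8, 9, 12); from (R)-carvone the target is 8 steps away.

**Steps most likely to fail and their fallbacks.**

Step 5: hydrogen‑atom transfer to the vinyl sulfone, or quenching of the tertiary radical before it cyclises (net hydrogenation of the isopropenyl group), may outrun ring closure. The fallback generates the same radical by a polar addition followed by a tin‑hydride chain. It sets out from 8: Markovnikov addition of HBr (HBr/AcOH, 0 °C) to the isopropenyl group should give the tertiary bromide F1. Slow addition of Bu3SnH with AIBN in benzene at 80 °C should then effect the same 6‑endo cyclisation onto the vinyl sulfone, and the route is rejoined at 9.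

Step 6: cleavage of the C–S bond may stay incomplete through α‑deprotonation of the sulfone by the amide base formed in ammonia, and that base may consume the triflating agent so that O‑triflation stalls. The fallback separates the two events and sets out from 9. Conjugate reduction with LiBH(s-Bu)3 (THF, −78 °C) should give the sulfonyl lithium enolate F2, which is trapped in the same flask with PhNTf2 as the sulfonyl enol triflate F3. Negishi coupling of F3 with 13 under the conditions of step 7 should give the sulfonyl silylalkyne F4. Reductive desulfonylation with Mg in MeOH (HgCl2 cat., 50 °C) then rejoins the route at 14.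

Step 7: oxidative addition and reductive elimination at the hindered, tetrasubstituted triflate may be slow enough for β‑hydride elimination or protodemetalation of the alkyl partner to take over. The fallback builds C9–C11 by carbonylation and C11–C12 by alkylation, and sets out from 11. Methoxycarbonylation (Pd(OAc)2, PPh3, CO, MeOH, Et3N, DMF, 60 °C) should give the methyl ester F5. Reduction with i-Bu2AlH (CH2Cl2, −78 °C) should give the allylic alcohol F6, and PBr3 (Et2O, 0 °C) the allylic bromide F7. Displacement of the bromide with 3‑lithio‑1‑(trimethylsilyl)propyne (from 1‑(trimethylsilyl)propyne and n‑BuLi, THF, −78 °C) rejoins the route at 14.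

Further compounds
F1 | step 5 | (5R,6S)-5-(2-bromopropan-2-yl)-2,6-dimethyl-6-[2-(phenylsulfonyl)prop-2-en-1-yl]cyclohex-2-en-1-one | O=C1C(C)=CC[C@@H](C(C)(C)Br)[C@]1(C)CC(=C)S(=O)(=O)c1ccccc1
F2 | step 6 | lithium (4aS,8aS)-2,5,5,8a-tetramethyl-7-(phenylsulfonyl)-3,4,4a,5,6,7,8,8a-octahydronaphthalen-1-olate | [Li]OC1=C(C)CC[C@H]2C(C)(C)CC(S(=O)(=O)c3ccccc3)C[C@]12C
F3 | step 6 | (4aS,8aS)-2,5,5,8a-tetramethyl-7-(phenylsulfonyl)-3,4,4a,5,6,7,8,8a-octahydronaphthalen-1-yl trifluoromethanesulfonate | O=S(=O)(OC1=C(C)CC[C@H]2C(C)(C)CC(S(=O)(=O)c3ccccc3)C[C@]12C)C(F)(F)F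
F4 | step 6 | trimethyl{4-[(4aS,8aS)-2,5,5,8a-tetramethyl-7-(phenylsulfonyl)-3,4,4a,5,6,7,8,8a-octahydronaphthalen-1-yl]but-1-yn-1-yl}silane | C[Si](C)(C)C#CCCC1=C(C)CC[C@H]2C(C)(C)CC(S(=O)(=O)c3ccccc3)C[C@]12C
F5 | step 7 | methyl (4aS,8aS)-2,5,5,8a-tetramethyl-3,4,4a,5,6,7,8,8a-octahydronaphthalene-1-carboxylate | COC(=O)C1=C(C)CC[C@H]2C(C)(C)CCC[C@]12C
F6 | step 7 | [(4aS,8aS)-2,5,5,8a-tetramethyl-3,4,4a,5,6,7,8,8a-octahydronaphthalen-1-yl]methanol | OCC1=C(C)CC[C@H]2C(C)(C)CCC[C@]12C
F7 | step 7 | (4aS,8aS)-1-(bromomethyl)-2,5,5,8a-tetramethyl-3,4,4a,5,6,7,8,8a-octahydronaphthalene | BrCC1=C(C)CC[C@H]2C(C)(C)CCC[C@]12C
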